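**Strategy.** Ring A (the trione: C1(=O), C2 acyl-bearing, C3 enol, C4 diprenylated, C5(=O), C6 spiro) is built last, by a [3+3] union of 6-methylheptane-2,4-dione with a malonate-derived spiro carbon. The key step exploits the cis-1,3-diaxial relation between the C4' hydroxyl of hydrindane ring B and the C5 carbonyl: held as a bridged γ-lactone, it distinguishes the two carbonyls on C6. The diketone dianion opens the lactone with its terminal carbon (C4–C5), then its central carbon closes ring A onto the remaining ester (C1–C2, Claisen), freeing the C4' alcohol. The precursor is a tricyclic lactone methyl ester made from cyclopentenone; bis-prenylation at C4 finishes the route.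

Key step: step 5

Numbering: ring A as above; the hydrindane (ring B six-membered, ring C five-membered) carries primed locants C1'–C7a', with C6' identical to the spiro carbon C6. The ring fusion is trans.

Absolute configuration: the ferrocenyl diphosphine enantiomer used in step 1 is the one that delivers the isopropenyl group to the enone face that gives the 3S ketone.

Step 1
Reactants: 1 cyclopent-2-en-1-one; 2 isopropenylmagnesium bromide; 3 N,N-dimethylmethyleneiminium iodide (Eschenmoser's salt)
Product: 5 (2S,3S)-2-[(dimethylamino)methyl]-3-(prop-1-en-2-yl)cyclopentan-1-one, via bromomagnesium enolate 4 (not isolated)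
Conditions: CuBr·SMe2 (5 mol %), 1-[2-(diphenylphosphino)ferrocenyl]ethyldicyclohexylphosphine (Josiphos, 6 mol %, whichever enantiomer leads to the 3S ketone), t-BuOMe, −75 °C; then 3, THF, −75 °C → rt
Reagents that add atoms: isopropenylmagnesium bromide, CC(=C)[Mg]Br; N,N-dimethylmethyleneiminium iodide, C=[N+](C)C.[I-]
Why: Copper-catalysed asymmetric conjugate addition of a Grignard reagent sets C3a' by ligand-controlled facial selectivity, and the regiodefined magnesium enolate 4 is aminomethylated (Mannich reaction) anti to the new isopropenyl group, which should give the trans-2,3 pattern (C7a').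

Step 2
Reactants: 5 (2S,3S)-2-[(dimethylamino)methyl]-3-(prop-1-en-2-yl)cyclopentan-1-one; 6 dimethyl malonate
Product: 9 dimethyl 2-{[(1R,2S)-5-oxo-2-(prop-1-en-2-yl)cyclopentyl]methyl}propanedioate, via methiodide 7 (not isolated), via methylene ketone 8 (not isolated)
Conditions: MeI (1.05 equiv), THF, rt, then evaporation; dimethyl malonate (3 equiv), NaOMe (1.2 equiv), MeOH, 0 °C → rt; AcOH
Reagents that add atoms: dimethyl malonate, COC(=O)CC(=O)OC
Why: N-methylation and base-induced loss of trimethylamine release the exocyclic enone 8 in situ, to which sodium dimethyl malonate adds (Michael addition to a Mannich-base-derived enone); C7a' is set on protonation and should equilibrate to the trans isomer under the basic conditions.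

Step 3
Reactants: 9 dimethyl 2-{[(1R,2S)-5-oxo-2-(prop-1-en-2-yl)cyclopentyl]methyl}propanedioate; 10 methylmagnesium bromide
Product: 11 dimethyl 2-{[(1R,2S,5S)-2-hydroxy-2-methyl-5-(prop-1-en-2-yl)cyclopentyl]methyl}propanedioate
Conditions: CeCl3 (anhydrous, 1.5 equiv), MeMgBr (3 equiv), THF, −78 °C; aq NH4Cl
Reagents that add atoms: methylmagnesium bromide, C[Mg]Br
Why: Organocerium (Imamoto) 1,2-addition to the ketone, with the malonate masked as its enolate by the first equivalent, should occur anti to the adjacent C7a' side chain (1,2-induction by the α-substituent of a cyclopentanone), placing the C1' methyl trans and the C1' hydroxyl cis to that chain.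

Step 4
Reactants: 11 dimethyl 2-{[(1R,2S,5S)-2-hydroxy-2-methyl-5-(prop-1-en-2-yl)cyclopentyl]methyl}propanedioate
Product: 12 tricyclic lactone ester: 6-methyl ester 6,4-lactone of (1S,3aS,4R,6R,7aR)-1,4-dihydroxy-1,4-dimethyloctahydro-1H-indene-6,6-dicarboxylic acid (trans ring fusion; the axial carboxyl on C6' closed onto the C4' oxygen)
Conditions: Mn(OAc)3·2H2O (2.3 equiv), KOAc, AcOH, 70 °C
Reagents that add atoms: none
Why: Manganese triacetate oxidative free-radical cyclisation with γ-lactone annulation: the malonyl radical should close ring B 6-endo on the isopropenyl CH2 (5-exo would give a trans-fused bicyclo[3.3.0]octane), the tertiary C4' radical is oxidised to the cation, and only the axial ester carbonyl on C6 can reach it, so lactonisation with loss of the ester methyl sets C4' (oxygen axial, methyl equatorial) and the spiro carbon C6 in one event.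

Step 5
Reactants: 12 tricyclic lactone ester; 13 6-methylheptane-2,4-dione
Product: 16 des-prenyl spiro trione: (6S)-3-hydroxy-2-(3-methylbutanoyl)cyclohex-2-ene-1,5-dione whose C6 is C6' of (1'S,3a'S,4'R,7a'R)-1',4'-dimethyloctahydro-1H-indene-1',4'-diol (C4 still CH2), via dilithio dianion 14 (not isolated), via triketo ester 15 (not isolated)
Conditions: 13 (2.2 equiv), LiN(iPr)2 (5.5 equiv), THF, −78 → 0 °C; then 12, −78 °C → rt, then 45 °C; aq HCl
Reagents that add atoms: 6-methylheptane-2,4-dione, CC(=O)CC(=O)CC(C)C
Why: The terminal carbon of dianion 14 acylates at the strained γ-lactone carbonyl of 12, whose collapse releases the axial C4' alkoxide and gives triketo ester 15 as its polyanion; its doubly activated central carbon (C2) then adds to the remaining methyl ester and expels methoxide, forming the C1–C2 bond and ring A. The closest known reactions are the acylation of β-diketone dianions by esters and the Claisen cyclisation of 3,5,7-triketo esters to acylphloroglucinols. Ring A closes 6-(enolexo)-exo-trig. No new stereocentre forms: the spiro configuration is already fixed in 12, because only the carbonyl cis-diaxial to the C4' oxygen can be the lactone, so that carbonyl becomes C5 and the ester becomes C1, and the lactone cannot migrate to the other carbonyl. The step needs the lactone to react before the ester, which ring strain, the s-cis lactone geometry and a first stage at −78 °C should secure, and it needs the dianion to form at the methyl terminus, which kinetic deprotonation secures. Claisen closure should beat aldol closure because C6 is quaternary and the only aldol donor is the singly activated isobutyl CH2, and deprotonation of the enolised product drives both acyl transfers forward.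

Step 6
Reactants: 16 des-prenyl spiro trione; 17 1-bromo-3-methylbut-2-ene (prenyl bromide)
Product: 18 CNP0198642.4: (6S)-3-hydroxy-2-(3-methylbutanoyl)-4,4-bis(3-methylbut-2-en-1-yl)cyclohex-2-ene-1,5-dione whose C6 is C6' of (1'S,3a'S,4'R,7a'R)-1',4'-dimethyloctahydro-1H-indene-1',4'-diol
Conditions: prenyl bromide (2.5 equiv), NaOMe (3.2 equiv), MeOH, 0 °C → rt; aq HCl
Reagents that add atoms: 1-bromo-3-methylbut-2-ene, CC(C)=CCBr
Why: Double C-alkylation of the cyclic β-triketone anion at C4, the only ring carbon still bearing hydrogen (the gem-dialkylation that turns acylphloroglucinols into lupulone- and leptospermone-type triones); the protic medium should favour C- over O-alkylation and the tertiary alcohols should not react.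

**Compound list**

1 | cyclopent-2-en-1-one | O=C1C=CCC1 | starting material
2 | isopropenylmagnesium bromide | CC(=C)[Mg]Br | starting material
3 | N,N-dimethylmethyleneiminium iodide (Eschenmoser's salt) | C=[N+](C)C.[I-] | starting material
4 | bromomagnesium (S)-3-(prop-1-en-2-yl)cyclopent-1-en-1-olate | CC(=C)[C@H]1CCC(O[Mg]Br)=C1 | intermediate
5 | (2S,3S)-2-[(dimethylamino)methyl]-3-(prop-1-en-2-yl)cyclopentan-1-one | CN(C)C[C@@H]1[C@H](CCC1=O)C(C)=C | intermediate
6 | dimethyl malonate | COC(=O)CC(=O)OC | starting material
7 | N,N,N-trimethyl-1-[(1S,5S)-2-oxo-5-(prop-1-en-2-yl)cyclopentyl]methanaminium iodide | C[N+](C)(C)C[C@@H]1[C@H](CCC1=O)C(C)=C.[I-] | intermediate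
8 | (R)-2-methylidene-3-(prop-1-en-2-yl)cyclopentan-1-one | C=C1[C@H](CCC1=O)C(C)=C | intermediate
9 | dimethyl 2-{[(1R,2S)-5-oxo-2-(prop-1-en-2-yl)cyclopentyl]methyl}propanedioate | COC(=O)C(C(=O)OC)C[C@@H]1[C@H](CCC1=O)C(C)=C | intermediate
10 | methylmagnesium bromide | C[Mg]Br | starting material
11 | dimethyl 2-{[(1R,2S,5S)-2-hydroxy-2-methyl-5-(prop-1-en-2-yl)cyclopentyl]methyl}propanedioate | COC(=O)C(C(=O)OC)C[C@@H]1[C@H](CC[C@]1(C)O)C(C)=C | intermediate
12 | tricyclic lactone ester: 6-methyl ester 6,4-lactone of (1S,3aS,4R,6R,7aR)-1,4-dihydroxy-1,4-dimethyloctahydro-1H-indene-6,6-dicarboxylic acid | O=C1[C@@]2(C[C@@H]3[C@H](CC[C@]3(C)O)[C@](C)(O1)C2)C(=O)OC | intermediate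
13 | 6-methylheptane-2,4-dione | CC(=O)CC(=O)CC(C)C | starting material
14 | dilithium 6-methylhepta-1,3-diene-2,4-diolate (dianion of 13) | [Li+].[Li+].C=C([O-])C=C([O-])CC(C)C | intermediate
15 | methyl (1S,3aS,4R,6S,7aR)-1,4-dihydroxy-1,4-dimethyl-6-(7-methyl-3,5-dioxooctanoyl)octahydro-1H-indene-6-carboxylate | CC(C)CC(=O)CC(=O)CC(=O)[C@@]1(C[C@@H]2[C@H](CC[C@]2(C)O)[C@](C)(O)C1)C(=O)OC | intermediate
16 | des-prenyl spiro trione: (6S)-3-hydroxy-2-(3-methylbutanoyl)cyclohex-2-ene-1,5-dione spiro-linked at C6 to C6' of (1'S,3a'S,4'R,7a'R)-1',4'-dimethyloctahydro-1H-indene-1',4'-diol | C1C(=O)[C@@]2(C[C@@H]3[C@H](CC[C@]3(C)O)[C@](C)(O)C2)C(=O)C(C(=O)CC(C)C)=C1O | intermediate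
17 | 1-bromo-3-methylbut-2-ene (prenyl bromide) | CC(C)=CCBr | starting material
18 | CNP0198642.4: 16 with two 3-methylbut-2-en-1-yl groups on C4 | CC(C)=CCC1(CC=C(C)C)C(=O)[C@@]2(C[C@@H]3[C@H](CC[C@]3(C)O)[C@](C)(O)C2)C(=O)C(C(=O)CC(C)C)=C1O | target

**Total step count:** 6. **Longest linear sequence:** 6 steps (from cyclopent-2-en-1-one).

**Steps most likely to fail**

Step 5 (key step). The dianion may acylate at the methyl ester before the lactone, which would reverse the orientation of ring A on the spiro carbon. The Claisen closure may also stall, with the triketo ester reverting to lactone through attack of the freed C4' alkoxide. The fallback sets out from 12 and comes back to the route at 16. iBu2AlH in CH2Cl2 at −78 °C should reduce the strained lactone in preference to the methyl ester and give the bridged lactol F1. In its open hydroxy aldehyde form this should take up dianion 14 at −78 °C in an aldol addition and give the aldol adduct F2. Dess–Martin oxidation of the new secondary alcohol should then give triketo ester 15 as an isolated compound, which NaOMe in MeOH closes to 16 in a separate Claisen condensation.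

Step 4. Oxidation of the tertiary C4' radical may end in proton loss to alkenes or in acetate capture instead of lactonisation, and slow enolisation of the monoalkyl malonate by the manganese salt may expose the tertiary alcohol to prolonged heating in acid. The fallback sets out from 11 and comes back at 12 by polar chemistry. Ene-type chlorination of the isopropenyl group (Ca(OCl)2, solid CO2, CH2Cl2/H2O) should give the allylic chloride F3. NaH in THF should then close ring B by intramolecular malonate alkylation, which gives the methylidene diester F4 whichever allyl terminus is attacked. CF3CO2H in CH2Cl2 at 0 °C should protonate the exocyclic alkene, and the axial ester captures the C4' cation to give 12 after aqueous work-up.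

Step 1. Facial selectivity may be poor when an sp2 Grignard reagent is transferred to cyclopentenone under copper catalysis, and this step is the only source of absolute configuration. The fallback sets out from 1 and comes back at 5. The same conjugate addition and Mannich trapping run without chiral ligand (CuI, LiCl, THF, −78 °C) should give the racemic trans Mannich base F5. Crystallisation with O,O'-di-p-toluoyltartaric acid (enantiomer chosen so that the wanted salt is the less soluble one) should give the diastereomerically pure hydrogen tartrate salt F6 of the (2S,3S) base. Aqueous NaHCO3 liberates 5.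

**Further compounds**

F1 | step 5 | bridged lactol: methyl (1S,3aS,4R,6S,7aR)-1-hydroxy-1,4-dimethyloctahydro-1H-indene-6-carboxylate bearing a hydroxy-substituted CH–O bridge from C6' to the C4' oxygen | OC1[C@@]2(C[C@@H]3[C@H](CC[C@]3(C)O)[C@](C)(O1)C2)C(=O)OC
F2 | step 5 | aldol adduct: methyl (1S,3aS,4R,6S,7aR)-1,4-dihydroxy-6-(1-hydroxy-7-methyl-3,5-dioxooctyl)-1,4-dimethyloctahydro-1H-indene-6-carboxylate | CC(C)CC(=O)CC(=O)CC(O)[C@@]1(C[C@@H]2[C@H](CC[C@]2(C)O)[C@](C)(O)C1)C(=O)OC
F3 | step 4 | allylic chloride: dimethyl 2-{[(1R,2S,5S)-5-(3-chloroprop-1-en-2-yl)-2-hydroxy-2-methylcyclopentyl]methyl}propanedioate | COC(=O)C(C(=O)OC)C[C@@H]1[C@H](CC[C@]1(C)O)C(=C)CCl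
F4 | step 4 | methylidene diester: dimethyl (1S,3aS,7aR)-1-hydroxy-1-methyl-4-methylideneoctahydro-6H-indene-6,6-dicarboxylate | COC(=O)C1(C(=O)OC)C[C@@H]2[C@H](CC[C@]2(C)O)C(=C)C1
F5 | step 1 | racemic trans-2-[(dimethylamino)methyl]-3-(prop-1-en-2-yl)cyclopentan-1-one | CN(C)C[C@@H]1[C@H](CCC1=O)C(C)=C.CN(C)C[C@H]1[C@@H](CCC1=O)C(C)=C
F6 | step 1 | (2S,3S)-Mannich base hydrogen 2,3-bis[(4-methylbenzoyl)oxy]butanedioate salt (the SMILES omits the stereocentres of the enantiopure acid) | C[NH+](C)C[C@@H]1[C@H](CCC1=O)C(C)=C.[O-]C(=O)C(OC(=O)c1ccc(C)cc1)C(OC(=O)c1ccc(C)cc1)C(O)=O
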